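Late times were the question: how much target each flask below held at 6.0 h, judged from the grey run.

| flask | substrate | partner | third reagent | gas | remark | time |
|---|---|---|---|---|---|---|
| grey | 22 mM | 26 mM | 40 mM | 2.8 mM (held) | run made earlier |  |
| winter | 20 mM | 20.0 mM | 25.0 mM | 2.8 mM (held) |  | 6.0 h |
| dusk | 20 mM | 26.0 mM | 40.0 mM | 2.8 mM (held) |  | 6.0 h |
| autumn | 40 mM | 50.0 mM | 12.0 mM | 2.8 mM (held) |  | 6.0 h |
| midnight | 60 mM | 12.0 mM | 10.0 mM | 2.8 mM (held) |  | 6.0 h |

grey run (percent of the substrate charged): time / min: target / % = 12.0: 1.7; 30.0: 4.3; 60.0: 13.6; 90.0: 24.7; 120: 31.3

(each reading ± 1 percentage point)

1. all flasks from highest to lowest amount of target, in percent of the substrate charged, at 6.0 h (winter / dusk / autumn / midnight)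
2. the amount of target, in percent of the substrate charged of the flask you put first, at 6.0 h
3. the amount of target, in percent of the substrate charged of the flask you put last, at 6.0 h

- the numbers in the tables scatter with a standard deviation of 1 percentage point
- at the start none of the gas is in solution

Two numbers from grey would not go together. Grey gained 18 percentage points in its last 60.0 min, and that line carried on to 6.0 h read 102% of the substrate charged, more than the charge, though I allowed one target per substrate. The trouble cleared when I followed the fraction not yet target instead of the fraction made. In grey it fell from 86.4% at 60.0 min to 68.7% at 120 min, and I assumed that equal times remove equal shares of it, as in a first-order decay, which never crosses zero. Those readings gave 262 min as the clearing time, the time for the fraction not yet target to shrink by a factor of e. Traced back to a fraction of one, the decay started at 21.7 min, a dead time that fits grey's slow start.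

Dusk has grey's partner and third reagent, 26.0 mM and 40.0 mM, and less substrate, 20 mM against 22 mM, so I kept both figures. From the dead time to 6.0 h, the fraction not yet target came to 27.5%, and I committed to 72.5% of target in dusk.

The forecast gave dusk > winter > autumn > midnight, with 62% for dusk (range 48% to 78%) and 13% for midnight (range 7% to 17%). It added: “The stoichiometry and any dependence on the third reagent are assumed, not shown by the data, so the ranges are wide.” My dusk figure stood higher than the forecast's 62%, but inside its range.

The flasks came out dusk > winter > autumn > midnight, with dusk at 68.1% and midnight at 8.32%, and the steps behind them were these:

    substrate + partner → intermediate A (k = 0.0120 /M/s)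
    second reagent + intermediate A → intermediate B (k = 0.0660 /M/s)
    substrate + second reagent → side product (k = 0.00200 /M/s)
    third reagent + intermediate B ⇌ target (K = 150 /M, k = 0.140 /M/s)
    gas ⇌ second reagent, rate k5*(csat - [second reagent]) (kL = 0.0110 /s)

Dusk's fraction not yet target was 31.9% against my 27.5%. In dusk, intermediate B held more of that remainder than any other species, at 17.5%. Winter has 20.0 mM of partner and 25.0 mM of third reagent; I stretched the clearing time by the ratio of the partner charges to 340 min, made no change for the third reagent, kept the dead time, and so put winter's fraction not yet target at 37.0%. Winter actually stood at 48.4% after 6.00 h, with intermediate B at 23.8%.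

The numbers in the tables are calculated with constants of no real substance; noise was put on by code.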